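## Analysis of the target

The target 44 is a 5-6-11 tricycle. A cyclohexene (ring B: C18, C19, C21, C25, C27, C29) is cis-fused along C21–C25 to a cyclopentane (C21, C22, C23, C24, C25). C22 and C18 are bridged by the chain C2–C3–C8–C9–C10–C16–C17, which completes the eleven-membered ring.

There are seven stereocentres (3S, 10R, 21S, 22R, 25S, 27R, 29R). H21, H22, the angular methyl C26 and the C27 hydroxyl lie on one face (β); the C29 hydroxyl lies on the other, so the ring B diol is trans. The C22–C2 bond is α, cis to C19, which is what allows the bridge to close. C3 and C10 sit in the large ring and cannot be relayed reliably from the core.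

Sensitive groups are the tetrasubstituted C18=C19 alkene with its allylic C29 alcohol, the allylic acetate next to the 1,1-disubstituted C1=C2 alkene, and two acetylated hydroxyls that must be told apart from two free ones. The difficulties are the quaternary C25 flanked by four contiguous ring stereocentres, the fully substituted alkene, and a medium ring that is strained and slow to close.

The strategy rests on C22. It is a cyclopentane carbon carrying C2 as a one-carbon branch at the ketone oxidation level (C=CH2 is a masked C=O). That is the pattern left when a cyclohexane containing C2 contracts by a 1,2-shift of the C2–C23 bond to C22, so the hydrindane maps onto a cis-decalin in which C2 is a ring carbinol carbon.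

## Retrosynthetic reasoning

**End game (44 back to 40).** The two free hydroxyls of 44 are carried as silyl ethers (43) and the two acetates as 4-methoxybenzyl ethers (41, via diol 42), so the four oxygens stay differentiated. C1 is removed as the last carbon: the C1=C2 alkene comes from the C2 ketone of 40 by methylenation. This ketone is exactly what the ring contraction leaves behind.

**C8–C9 (40 back to 38).** The large ring is cut between C8 and C9. These are the only two adjacent ring carbons that are plain methylenes, and the cut leaves a vinyl group on each of the preformed stereocentres C3 and C10. The forward reaction is ring-closing metathesis of 38 to 39 followed by hydrogenation of the new disubstituted alkene only.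

**C22–C23 (38 back to 36, the key disconnection).** Breaking C22–C23 and re-forming C2–C23 turns the cyclopentyl ketone 38 into the cis-decalin 36, with a tertiary hydroxyl at C2 and a mesylate at C22. The forward semipinacol shift builds the cyclopentane and sets C22 with inversion, so C22 must carry its oxygen α in 36. C21 and C25 come unchanged from a cis-decalin.

**C2–C3 (36 back to 31 and 33).** The tertiary carbinol is opened at C2–C3: the γ-alkoxyallyl chromium reagent 33 (from acetal 10) adds to the C2 ketone of 31. This one step brings in C3 with its oxygen and vinyl group and sets C2 and C3. External reagents reach ring A from the convex β face, which places the hydroxyl α, cis to the C22 oxygen as required. Ester cleavage (35) and mesylation give 36.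

**C22–O (31 back to 29).** The same convex-face rule means an oxidant can only put oxygen on C22 from the β face, the wrong one. The oxygen is therefore introduced β (30, from silyl enol ether 29) and inverted by an SN2 esterification to 31. This inversion is the repair that makes the required α-mesylate accessible.

**Ring B diol and C17–C18 (29 back to 23 and 8).** Enol ether 29 comes from diol ketone 28, whose 29α hydroxyl arises by hydroxyl-directed reduction of the enone in 27. The side chain is cut at C17–C18, an sp3–sp2 bond made by cross-coupling of iodoenone 23 with the borate 25 derived from iodide 8. This gives 26, and acid unmasking gives 27.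

**C19–C20 and the C29 oxygen (23 back to 11).** Iodoenone 23 comes from enone 22. The C19 methyl and the C29 oxygen are installed together: methyl addition to the C19 ketone of enone 20 and oxidative 1,3-transposition of the tertiary allylic alcohol 21. Enone 20 comes from ketone 18. Its C19 oxygen is introduced at the γ-position of the Wieland–Miescher enone through dienyl silyl ether 14 (15), its cis ring fusion by hydrogenation (16), with the C2 ketone masked (17). The C27 alcohol and C25 come from the commercial enedione 11 by a known selective reduction (12, 13).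

**Side chain and reagent (8 back to 1 and 4; 10 back to 9).** C10 is set by an iridium-catalysed allylic alkylation of carbonate 3 (from diol 1 via 2) with malonate 4, which makes the C10–C16 bond (5). Decarboxylation (6), reduction (7) and iodination give 8. Acetal 10 comes from acrolein diethyl acetal 9.

## Alternatives that were turned down

**Alternative 1:** Ring B is taken back to a five-membered ring with a three-membered ring fused across C18–C27 (C29 as apex). In the forward step a cation at C19 breaks C18–C27, giving the C18=C19 alkene and the C27 ketone of A1.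
- For it: the tetrasubstituted alkene, with methyl and chain in place, and the C27 carbonyl appear regiospecifically in one step. This is stronger than the chosen route, which spends steps 10–19 on the same alkene.
- Against it: A1 has no oxygen at C29, so the trans-diol must be finished on the complete tricycle. Hydroxylation next to the C27 ketone would come from the exposed face and would then have to be corrected, all in the presence of the large ring, the exocyclic alkene and two allylic ethers. A1 already contains the eleven-membered ring, so the key step comes after the macrocyclisation, on the most advanced material. The fused alkoxycyclopropane on a fully substituted carbon next to quaternary C25 is itself hard to build.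
- Comparison: the chosen route is longer, but its key step acts on a cis-decalin derived from a cheap enantiopure enedione, before the large ring exists, and it finishes the diol early.

**Alternative 2:** Three bonds (C21–C25, C22–C23, C23–C24) are cut. In the forward Pauson–Khand reaction the C21–C22 alkyne, the C24=C25 alkene and CO combine to close both carbocycles and give A2.
- For it: the hydrindane and the quaternary C25 are built convergently in one step, and ring B substituents can come from acyclic stereocontrolled chemistry. In ring-construction economy it is stronger.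
- Against it: A2 carries a C23 carbonyl that the target lacks and that must be removed from a sensitive dienone. The C21=C22 alkene must then be reduced to set H21 and H22, both β, while the C18=C19 alkene survives. Control at C25 rests only on the neighbouring silyl ether. A cyclohexene closed onto a 1,1-disubstituted alkene with a quaternary centre is the less favourable class of this annulation. The large ring is still to be made.
- Comparison: the chosen route sets C21 by a well-behaved octalone hydrogenation and C22 stereospecifically in the migration, and it leaves no excess oxygen to remove.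

**Alternative 3:** C21–C22 is formed while C3–C18 breaks in an anionic [3,3] shift. The cyclopentane closes and a seven-membered ring expands to the eleven-membered ring of A3.
- For it: the medium ring is made by ring expansion, not by end-to-end closure. This avoids the metathesis that is a real risk of the chosen route, and it is clearly stronger on this point.
- Against it: C21 and C22 are both created in the sigmatropic transition state of a constrained spiro system, and their relation to C25 depends on chair versus boat. A3 has a methylene at C2 and the ketone at C3, so the exocyclic alkene and the (S)-carbinol at C3 must be installed on the macrocycle, with regiochemistry (C2 versus C8) and conformational control both open.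
- Comparison: the chosen route fixes C3 in an acyclic transition state before ring closure and C22 by inversion, at the price of a macrocyclisation.

Key step: step 28

## Conventions and assumptions

- Atom locants are those of the target in the order of its SMILES and are kept for all intermediates. β is the face of the angular methyl C26 and α the other face. Ring A is C2–C23–C24–C25–C21–C22; ring B is C25–C27–C29–C18–C19–C21.
- Assumption: (E)-but-2-ene-1,4-diol, acrolein diethyl acetal and the (S)-Wieland–Miescher ketone are purchased.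
- The C19 carbinol centres of 15, 16, 17 and 21 are drawn as the expected epimers. Either epimer serves, because C19 becomes sp2.
- Abbreviations: TBS = tert-butyldimethylsilyl, PMB = 4-methoxybenzyl, Bz = benzoyl, Ms = methanesulfonyl.

## Route

Step 1
Reactants: 1 (E)-but-2-ene-1,4-diol
Product: 2 (E)-4-[(4-methoxybenzyl)oxy]but-2-en-1-ol
Conditions: NaH (1 equiv), 4-methoxybenzyl chloride (1 equiv), Bu4NI (cat.), diol in excess, THF, 0 °C to rt
Reagents that add atoms: 4-methoxybenzyl chloride COc1ccc(CCl)cc1
Why: Williamson etherification; the excess of the symmetric diol should limit double alkylation, and no stereocentre is involved.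

Step 2
Reactants: 2 (E)-4-[(4-methoxybenzyl)oxy]but-2-en-1-ol
Product: 3 (E)-4-[(4-methoxybenzyl)oxy]but-2-en-1-yl methyl carbonate
Conditions: ClCO2Me, pyridine, CH2Cl2, 0 °C
Reagents that add atoms: methyl chloroformate COC(=O)Cl
Why: Acylation of the primary allylic alcohol gives the carbonate leaving group needed for allylic substitution.

Step 3
Reactants: 3 (E)-4-[(4-methoxybenzyl)oxy]but-2-en-1-yl methyl carbonate; 4 dimethyl malonate
Product: 5 dimethyl 2-[(2S)-1-[(4-methoxybenzyl)oxy]but-3-en-2-yl]malonate
Conditions: [Ir(cod)Cl]2 (2 mol%), BINOL-derived N,N-bis(1-phenylethyl)phosphoramidite (4 mol%, the enantiomer that delivers (S)-5), 1,5,7-triazabicyclo[4.4.0]dec-5-ene (cat.), THF, rt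
Reagents that add atoms: none
Why: Iridium-catalysed asymmetric allylic alkylation; the malonate attacks the substituted terminus of the allyl iridium intermediate, so the branched product with the vinyl group on C10 should form, and the ligand sets C10. The centre is labelled S here and R after step 4 only because the priorities change.

Step 4
Reactants: 5 dimethyl 2-[(2S)-1-[(4-methoxybenzyl)oxy]but-3-en-2-yl]malonate
Product: 6 methyl (3R)-3-{[(4-methoxybenzyl)oxy]methyl}pent-4-enoate
Conditions: LiCl, H2O, DMSO, 150 °C
Reagents that add atoms: none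
Why: Krapcho dealkoxycarbonylation of the malonate; the stereocentre is β to the ester and is not enolisable.

Step 5
Reactants: 6 methyl (3R)-3-{[(4-methoxybenzyl)oxy]methyl}pent-4-enoate
Product: 7 (3R)-3-{[(4-methoxybenzyl)oxy]methyl}pent-4-en-1-ol
Conditions: LiAlH4, Et2O, 0 °C
Reagents that add atoms: none
Why: Hydride reduction of the ester to the primary alcohol (C17).

Step 6
Reactants: 7 (3R)-3-{[(4-methoxybenzyl)oxy]methyl}pent-4-en-1-ol
Product: 8 1-({[(2R)-2-(2-iodoethyl)but-3-en-1-yl]oxy}methyl)-4-methoxybenzene
Conditions: I2, PPh3, imidazole, CH2Cl2, 0 °C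
Reagents that add atoms: iodine II
Why: Appel-type iodination of the primary alcohol by SN2 at C17.

Step 7
Reactants: 9 acrolein diethyl acetal (3,3-diethoxyprop-1-ene)
Product: 10 acrolein bis(4-methoxybenzyl) acetal (3,3-bis[(4-methoxybenzyl)oxy]prop-1-ene)
Conditions: 4-methoxybenzyl alcohol (2.2 equiv), pyridinium p-toluenesulfonate (cat.), cyclohexane, 60 °C, ethanol distilled off
Reagents that add atoms: 4-methoxybenzyl alcohol COc1ccc(CO)cc1
Why: Acid-catalysed transacetalisation, driven by removal of ethanol.

Step 8
Reactants: 11 (S)-Wieland–Miescher ketone [(8aS)-8a-methyl-3,4,8,8a-tetrahydronaphthalene-1,6(2H,7H)-dione]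
Product: 12 (4aS,5S)-5-hydroxy-4a-methyl-4,4a,5,6,7,8-hexahydronaphthalen-2(3H)-one (27β-alcohol)
Conditions: NaBH4 (0.3 equiv), EtOH, −10 °C
Reagents that add atoms: none
Why: Chemoselective reduction of the saturated ketone beside the enone; hydride adds from the face opposite the angular methyl and gives the 27β alcohol, a known selectivity for this enedione.

Step 9
Reactants: 12 (4aS,5S)-5-hydroxy-4a-methyl-4,4a,5,6,7,8-hexahydronaphthalen-2(3H)-one
Product: 13 27β-TBS ether of 12 (C2 enone; C22=C21)
Conditions: TBSCl, imidazole, DMF, 40 °C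
Reagents that add atoms: tert-butyldimethylsilyl chloride CC(C)(C)[Si](C)(C)Cl
Why: Silylation of the hindered secondary alcohol; the group has to survive base, organometallics and oxidants up to step 19.

Step 10
Reactants: 13 27β-TBS ether (C2 enone)
Product: 14 2-trimethylsilyloxy diene (C2=C22; C21=C19; 27β-OTBS)
Conditions: Me3SiOTf, Et3N, CH2Cl2, 0 °C
Reagents that add atoms: trimethylsilyl triflate C[Si](C)(C)OS(=O)(=O)C(F)(F)F
Why: Soft enolisation of the enone gives the thermodynamic heteroannular dienyl silyl ether, which moves the nucleophilic site to the γ-carbon C19.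

Step 11
Reactants: 14 2-trimethylsilyloxy diene
Product: 15 19β-hydroxy enone (C2 ketone; C22=C21; 27β-OTBS)
Conditions: mCPBA (1.05 equiv), NaHCO3, CH2Cl2, −20 °C; then dilute aq. HCl work-up
Reagents that add atoms: 3-chloroperbenzoic acid OOC(=O)c1cccc(Cl)c1
Why: Vinylogous Rubottom oxidation; the peracid attacks the terminal C21=C19 bond of the dienyl ether and the epoxide opens to the γ-hydroxy enone. Axial (β) attack is expected, but the C19 configuration is lost later.

Step 12
Reactants: 15 19β-hydroxy enone
Product: 16 cis-decalone (21β-H; 19β-OH; 27β-OTBS; C2 ketone)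
Conditions: H2 (1 atm), 5% Pd/C, EtOAc with pyridine (5 vol%), rt
Reagents that add atoms: none
Why: Heterogeneous hydrogenation of a Wieland–Miescher-type octalone, which is known to favour the cis-fused decalone; the β-hydroxyl can anchor the substrate to the catalyst on the same face, and pyridine should suppress allylic hydrogenolysis. This sets C21 (H cis to C26).

Step 13
Reactants: 16 cis-decalone (19β-OH; C2 ketone)
Product: 17 C2 ethylene ketal (19β-OH; 21β-H; 27β-OTBS)
Conditions: HOCH2CH2OH, pyridinium p-toluenesulfonate, benzene, reflux with water removal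
Reagents that add atoms: ethylene glycol OCCO
Why: Ketalisation of the unhindered C2 ketone, so that ring B can be worked on with bases and organometallics.

Step 14
Reactants: 17 C2 ethylene ketal (19β-OH)
Product: 18 19-ketone (C2 ketal; 21β-H; 27β-OTBS)
Conditions: Dess–Martin periodinane, NaHCO3, CH2Cl2, rt
Reagents that add atoms: none
Why: Buffered oxidation of the secondary alcohol; the neutral conditions should leave the now enolisable C21 untouched.

Step 15
Reactants: 18 19-ketone
Product: 20 enone (C19 ketone; C18=C29; C2 ketal; 27β-OTBS), via lithium enolate 19 (not isolated)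
Conditions: LiN(iPr)2, THF, −78 °C; then N-tert-butylbenzenesulfinimidoyl chloride, −78 °C
Reagents that add atoms: none
Why: Kinetic deprotonation takes place at the methylene C18 rather than the ring-fusion methine C21, and the sulfinimidoyl chloride dehydrogenates the enolate to the enone in the same flask; C21 is not touched.

Step 16
Reactants: 20 enone (C19 ketone; C18=C29)
Product: 21 19-methyl carbinol (19β-CH3; 19α-OH; C18=C29; C2 ketal; 27β-OTBS)
Conditions: MeLi, CeCl3, THF, −78 °C
Reagents that add atoms: methyllithium [Li]C
Why: 1,2-Addition of the weakly basic organocerium reagent to the enone carbonyl introduces C20 without enolising C21; attack from the convex face is expected, but the carbinol configuration does not matter.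

Step 17
Reactants: 21 19-methyl carbinol
Product: 22 transposed enone (C29 ketone; C18=C19 bearing C20; C2 ketal; 27β-OTBS)
Conditions: C5H5NH[CrO3Cl] (2 equiv), 4 Å molecular sieves, CH2Cl2, rt
Reagents that add atoms: pyridinium chlorochromate [O-][Cr](=O)(=O)Cl.c1cc[nH+]cc1
Why: Babler–Dauben oxidative transposition; the chromate ester of the tertiary allylic alcohol undergoes a [3,3] shift to C29 and is oxidised there, which places the oxygen on C29 and the methyl-bearing alkene at C18=C19 in one operation.

Step 18
Reactants: 22 transposed enone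
Product: 23 18-iodo enone (C29 ketone; C18(I)=C19)
Conditions: I2, pyridine, CH2Cl2, 0 °C to rt
Reagents that add atoms: iodine II
Why: α-Iodination of a cyclic enone by conjugate addition of pyridine, iodination of the enolate and elimination; the β-methyl slows but does not prevent it.

Step 19
Reactants: 23 18-iodo enone; 8 1-({[(2R)-2-(2-iodoethyl)but-3-en-1-yl]oxy}methyl)-4-methoxybenzene
Product: 26 18-alkyl enone (C29 ketone; C18=C19; chain C17–C16–C10(CH2OPMB)–CH=CH2; C2 ketal; 27β-OTBS), via alkyllithium 24 (not isolated), via lithium borate 25 (not isolated)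
Conditions: 8, t-BuLi (2 equiv), Et2O, −78 °C; B-methoxy-9-borabicyclo[3.3.1]nonane, THF, −78 °C to rt; then 23, Pd(dppf)Cl2 (5 mol%), AsPh3, Cs2CO3, DMF–H2O, rt
Reagents that add atoms: none
Why: B-alkyl Suzuki–Miyaura coupling of an α-iodoenone; iodine–lithium exchange and trapping with the borinate give the transferable alkyl borate, and the sp3–sp2 bond C17–C18 forms without touching C10. The pent-4-enyl lithium has no favourable cyclisation mode.

Step 20
Reactants: 26 18-alkyl enone (C2 ketal; 27β-OTBS)
Product: 27 27β-hydroxy 2,29-dione (C18=C19)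
Conditions: aq. HCl (2 M), THF, rt to 40 °C
Reagents that add atoms: water O
Why: Acid hydrolysis removes the dioxolane and the silyl ether together; the PMB ether, the enone and the terminal alkene should tolerate dilute aqueous acid.

Step 21
Reactants: 27 27β-hydroxy 2,29-dione
Product: 28 27β,29α-diol (C2 ketone; C18=C19)
Conditions: Me4NBH(OAc)3, MeCN–AcOH, −25 °C
Reagents that add atoms: none
Why: Evans–Saksena reduction; the 27β hydroxyl binds boron and delivers hydride to the β face of the neighbouring C29 carbonyl, which should give the 29α alcohol (trans-diol). The C2 ketone has no directing hydroxyl and is not reduced by this reagent.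

Step 22
Reactants: 28 27β,29α-diol (C2 ketone)
Product: 29 tris-TBS compound (27β-OTBS; 29α-OTBS; C2(OTBS)=C22 silyl enol ether)
Conditions: TBSOTf (3.5 equiv), Et3N, CH2Cl2, 0 °C to rt
Reagents that add atoms: tert-butyldimethylsilyl triflate CC(C)(C)[Si](C)(C)OS(=O)(=O)C(F)(F)F
Why: The triflate silylates both hindered hydroxyls and, with Et3N, converts the ketone to its silyl enol ether; cis-fused 2-decalones enolise toward the ring fusion, so the C2=C22 isomer is expected.

Step 23
Reactants: 29 tris-TBS compound (C2=C22 silyl enol ether)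
Product: 30 22β-hydroxy ketone (C2 ketone; 27β,29α-bis-OTBS)
Conditions: OsO4 (2 mol%), N-methylmorpholine N-oxide (1.1 equiv), acetone–H2O, 0 °C
Reagents that add atoms: N-methylmorpholine N-oxide C[N+]1([O-])CCOCC1
Why: Upjohn dihydroxylation of the electron-rich silyl enol ether, which should react well before the terminal and the hindered tetrasubstituted alkenes; the osmate ester collapses to the α-hydroxy ketone. The oxidant approaches the convex β face of the cis-decalin, so the hydroxyl is 22β, cis to H21.

Step 24
Reactants: 30 22β-hydroxy ketone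
Product: 31 22α-benzoate (C2 ketone; 27β,29α-bis-OTBS)
Conditions: PhCO2H, PPh3, iPrO2CN=NCO2iPr, toluene, 0 °C to rt
Reagents that add atoms: benzoic acid OC(=O)c1ccccc1
Why: Mitsunobu esterification with inversion; SN2 displacement is accelerated by the adjacent carbonyl, and no hydrogen is antiperiplanar to the leaving group (H21 is cis to it), so elimination is not available. The oxygen ends on the α face, where no external oxidant could have placed it.

Step 25
Reactants: 31 22α-benzoate; 10 acrolein bis(4-methoxybenzyl) acetal
Product: 34 tertiary alcohol (2α-OH; 2β side chain (3S)-CH(OPMB)CH=CH2; 22α-OBz; 27β,29α-bis-OTBS), via iodo ether 32 (not isolated), via allylchromium dichloride 33 (not isolated)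
Conditions: 10, Me3SiI, CrCl2, THF, −30 °C; then 31, −30 °C to rt
Reagents that add atoms: none
Why: Nozaki–Hiyama-type addition of an (E)-γ-alkoxyallylchromium reagent, which bonds through the oxygen-bearing carbon. Attack on the convex β face of the cis-decalone puts the new C2–C3 bond β and the hydroxyl α, cis to the benzoate. In the chair transition state with chromium on the less hindered C23 side of the carbonyl, the (E)-reagent should give the 2,3-anti adduct, which is 3S.

Step 26
Reactants: 34 tertiary alcohol (22α-OBz)
Product: 35 2α,22α-diol (side chain (3S)-CH(OPMB)CH=CH2 on C2; 27β,29α-bis-OTBS)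
Conditions: K2CO3, MeOH, rt
Reagents that add atoms: none
Why: Transesterification removes the benzoate; silyl and PMB ethers are stable, and C22 is no longer next to a carbonyl, so it cannot epimerise.

Step 27
Reactants: 35 2α,22α-diol
Product: 36 22α-mesylate (2α-OH; key precursor)
Conditions: MsCl, Et3N, CH2Cl2, −20 °C
Reagents that add atoms: methanesulfonyl chloride CS(=O)(=O)Cl
Why: Sulfonylation distinguishes the secondary from the tertiary hydroxyl; the cis arrangement of hydroxyl and mesylate cannot close to an epoxide.

Step 28
Reactants: 36 22α-mesylate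
Product: 38 hydrindane ketone (C2 ketone on C22; 22β-H; (3S)-OPMB; both vinyl-terminated chains; 27β,29α-bis-OTBS), via diethylaluminium alkoxide 37 (not isolated)
Conditions: Et3Al (3 equiv), CH2Cl2, −78 °C to 0 °C
Reagents that add atoms: none
Why: Et3Al converts the tertiary hydroxyl to the diethylaluminium alkoxide 37 and the Lewis acidic aluminium assists departure of the mesylate; as the C22–O bond ionises, the antiperiplanar ring bond C2–C23 shifts to C22 in a concerted 1,2-migration and the alkoxide oxygen becomes the C2 carbonyl. The closest known reaction type is the organoaluminium-promoted semipinacol rearrangement of 2-hydroxy sulfonates, used for ring contraction of cyclohexane-1,2-diol monosulfonates. The cyclopentane (C21, C22, C23, C24, C25) closes by contraction of the six-membered ring through a three-centre migration, not by an end-to-end cyclisation, so no ring-closure rule is at stake. The one new stereocentre, C22, forms with inversion because C23 enters anti to the leaving group, so the 22α mesylate fixed in step 24 gives the 22β hydrogen and the α acyl branch of the target; C21, C25 and C3 are not touched. The step needs the ring bond, not the C3 side chain or a hydride, to migrate. This is secured by the chair with equatorial mesylate (side chain equatorial, hydroxyl axial), which the preference of the two bulky vicinal silyl ethers for a trans-diaxial arrangement should favour, by the cis relation of hydroxyl and mesylate, which excludes epoxide formation, and by the low migratory aptitude of the oxygen-bearing C3. Low temperature and the absence of base should keep the new α-alkoxy ketone from epimerising at C3 or C22.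

Step 29
Reactants: 38 hydrindane ketone
Product: 39 macrocyclic enone (eleven-membered ring; C8=C9 as an E/Z mixture; C2 ketone)
Conditions: second-generation Grubbs catalyst (10 mol%), CH2Cl2 (1 mM), 40 °C
Reagents that add atoms: none
Why: Ring-closing metathesis of the two monosubstituted alkenes; the 1,1-disubstituted and tetrasubstituted positions are inert, the cis disposition of the two chains on the hydrindane brings the termini together, and high dilution is used against oligomerisation. The alkene geometry is removed in the next step.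

Step 30
Reactants: 39 macrocyclic enone
Product: 40 saturated macrocyclic ketone (C8–C9 reduced; C18=C19 retained)
Conditions: H2 (1 atm), RhCl(PPh3)3 (10 mol%), benzene, rt
Reagents that add atoms: none
Why: Homogeneous hydrogenation with this rhodium complex reduces disubstituted alkenes but not tetrasubstituted ones, and it leaves benzylic ethers and the ketone intact.

Step 31
Reactants: 40 saturated macrocyclic ketone
Product: 41 C2 exocyclic methylene compound (C1=C2; 3,11-bis-OPMB; 27,29-bis-OTBS)
Conditions: Cp2TiMe2, toluene, 70 °C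
Reagents that add atoms: dimethyltitanocene C[Ti](C)(C1C=CC=C1)C1C=CC=C1
Why: Petasis methylenation; the non-basic titanium methylidene converts hindered, enolisable ketones to 1,1-disubstituted alkenes without epimerising the flanking C3 and C22.

Step 32
Reactants: 41 C2 exocyclic methylene compound
Product: 42 3,11-diol (27,29-bis-OTBS)
Conditions: DDQ, CH2Cl2–pH 7 buffer, 0 °C
Reagents that add atoms: none
Why: Oxidative cleavage of both PMB ethers by hydride abstraction at the electron-rich benzylic position; silyl ethers and unactivated alkenes are untouched.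

Step 33
Reactants: 42 3,11-diol
Product: 43 3,11-diacetate (27,29-bis-OTBS)
Conditions: Ac2O, pyridine, 4-(dimethylamino)pyridine (cat.), CH2Cl2, rt
Reagents that add atoms: acetic anhydride CC(=O)OC(C)=O
Why: Acylation of the only two free hydroxyls; the future free diol is still silylated.

Step 34
Reactants: 43 3,11-diacetate
Product: 44 target CNP0193272.1
Conditions: HF·pyridine, pyridine–THF, 0 °C to rt
Reagents that add atoms: none
Why: Fluoride-mediated cleavage of the two secondary silyl ethers under buffered acidic conditions, which do not hydrolyse or shift the acetates.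

## Compound list

1 | (E)-but-2-ene-1,4-diol | OC/C=C/CO | starting material
2 | (E)-4-[(4-methoxybenzyl)oxy]but-2-en-1-ol | OC/C=C/COCc1ccc(OC)cc1 | intermediate
3 | (E)-4-[(4-methoxybenzyl)oxy]but-2-en-1-yl methyl carbonate | COC(=O)OC/C=C/COCc1ccc(OC)cc1 | intermediate
4 | dimethyl malonate | COC(=O)CC(=O)OC | starting material
5 | dimethyl 2-[(2S)-1-[(4-methoxybenzyl)oxy]but-3-en-2-yl]malonate | COC(=O)C(C(=O)OC)[C@@H](COCc1ccc(OC)cc1)C=C | intermediate
6 | methyl (3R)-3-{[(4-methoxybenzyl)oxy]methyl}pent-4-enoate | COC(=O)C[C@@H](COCc1ccc(OC)cc1)C=C | intermediate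
7 | (3R)-3-{[(4-methoxybenzyl)oxy]methyl}pent-4-en-1-ol | OCC[C@@H](COCc1ccc(OC)cc1)C=C | intermediate
8 | 1-({[(2R)-2-(2-iodoethyl)but-3-en-1-yl]oxy}methyl)-4-methoxybenzene | ICC[C@@H](COCc1ccc(OC)cc1)C=C | intermediate
9 | acrolein diethyl acetal | C=CC(OCC)OCC | starting material
10 | acrolein bis(4-methoxybenzyl) acetal | C=CC(OCc1ccc(OC)cc1)OCc1ccc(OC)cc1 | intermediate
11 | (S)-Wieland–Miescher ketone | O=C1CC[C@]2(C)C(=O)CCCC2=C1 | starting material
12 | (4aS,5S)-5-hydroxy-4a-methyl-4,4a,5,6,7,8-hexahydronaphthalen-2(3H)-one | O=C1CC[C@]2(C)[C@@H](O)CCCC2=C1 | intermediate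
13 | 27β-TBS ether of 12 | O=C1CC[C@]2(C)[C@@H](O[Si](C)(C)C(C)(C)C)CCCC2=C1 | intermediate
14 | 2-trimethylsilyloxy diene (C2=C22, C21=C19), 27β-OTBS | C[Si](C)(C)OC1=CC2=CCC[C@H](O[Si](C)(C)C(C)(C)C)[C@@]2(C)CC1 | intermediate
15 | 19β-hydroxy enone (C2 ketone, C22=C21), 27β-OTBS | O=C1CC[C@]2(C)[C@@H](O[Si](C)(C)C(C)(C)C)CC[C@@H](O)C2=C1 | intermediate
16 | cis-decalone, 21β-H, 19β-OH, 27β-OTBS | O=C1CC[C@]2(C)[C@@H](O[Si](C)(C)C(C)(C)C)CC[C@@H](O)[C@@H]2C1 | intermediate
17 | C2 ethylene ketal of 16 | O1CCOC13CC[C@]2(C)[C@@H](O[Si](C)(C)C(C)(C)C)CC[C@@H](O)[C@@H]2C3 | intermediate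
18 | 19-ketone, C2 ketal, 21β-H, 27β-OTBS | O1CCOC13CC[C@]2(C)[C@@H](O[Si](C)(C)C(C)(C)C)CCC(=O)[C@@H]2C3 | intermediate
19 | lithium enolate of 18 (C19(OLi)=C18) | O1CCOC13CC[C@]2(C)[C@@H](O[Si](C)(C)C(C)(C)C)CC=C(O[Li])[C@@H]2C3 | intermediate
20 | enone, C19 ketone, C18=C29, C2 ketal | O1CCOC13CC[C@]2(C)[C@@H](O[Si](C)(C)C(C)(C)C)C=CC(=O)[C@@H]2C3 | intermediate
21 | 19-methyl carbinol (19β-CH3, 19α-OH), C18=C29 | O1CCOC13CC[C@]2(C)[C@@H](O[Si](C)(C)C(C)(C)C)C=C[C@](C)(O)[C@@H]2C3 | intermediate
22 | transposed enone, C29 ketone, C18=C19(CH3) | O1CCOC13CC[C@]2(C)[C@@H](O[Si](C)(C)C(C)(C)C)C(=O)C=C(C)[C@@H]2C3 | intermediate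
23 | 18-iodo enone | O1CCOC13CC[C@]2(C)[C@@H](O[Si](C)(C)C(C)(C)C)C(=O)C(I)=C(C)[C@@H]2C3 | intermediate
24 | alkyllithium from 8 | [Li]CC[C@@H](COCc1ccc(OC)cc1)C=C | intermediate
25 | lithium B-alkyl-B-methoxy-9-borabicyclo[3.3.1]nonane borate | [Li+].CO[B-]1(CC[C@@H](COCc2ccc(OC)cc2)C=C)C2CCCC1CCC2 | intermediate
26 | 18-alkyl enone, C2 ketal, 27β-OTBS, (10R) chain | O1CCOC13CC[C@]2(C)[C@@H](O[Si](C)(C)C(C)(C)C)C(=O)C(CC[C@@H](COCc4ccc(OC)cc4)C=C)=C(C)[C@@H]2C3 | intermediate
27 | 27β-hydroxy 2,29-dione | O=C1CC[C@]2(C)[C@@H](O)C(=O)C(CC[C@@H](COCc3ccc(OC)cc3)C=C)=C(C)[C@@H]2C1 | intermediate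
28 | 27β,29α-diol, C2 ketone | O=C1CC[C@]2(C)[C@@H](O)[C@H](O)C(CC[C@@H](COCc3ccc(OC)cc3)C=C)=C(C)[C@@H]2C1 | intermediate
29 | tris-TBS compound, C2(OTBS)=C22 silyl enol ether | CC(C)(C)[Si](C)(C)OC=1CC[C@]2(C)[C@@H](O[Si](C)(C)C(C)(C)C)[C@H](O[Si](C)(C)C(C)(C)C)C(CC[C@@H](COCc3ccc(OC)cc3)C=C)=C(C)[C@@H]2C=1 | intermediate
30 | 22β-hydroxy ketone | O=C1CC[C@]2(C)[C@@H](O[Si](C)(C)C(C)(C)C)[C@H](O[Si](C)(C)C(C)(C)C)C(CC[C@@H](COCc3ccc(OC)cc3)C=C)=C(C)[C@@H]2[C@H]1O | intermediate
31 | 22α-benzoate ketone | O=C1CC[C@]2(C)[C@@H](O[Si](C)(C)C(C)(C)C)[C@H](O[Si](C)(C)C(C)(C)C)C(CC[C@@H](COCc3ccc(OC)cc3)C=C)=C(C)[C@@H]2[C@@H]1OC(=O)c1ccccc1 | intermediate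
32 | 1-iodoallyl 4-methoxybenzyl ether (racemic) | C=CC(I)OCc1ccc(OC)cc1 | intermediate
33 | (E)-[3-(4-methoxybenzyloxy)allyl]chromium dichloride | Cl[Cr](Cl)C/C=C/OCc1ccc(OC)cc1 | intermediate
34 | tertiary alcohol, 2α-OH, (3S) side chain, 22α-OBz | C=C[C@H](OCc3ccc(OC)cc3)[C@@]1(O)CC[C@]2(C)[C@@H](O[Si](C)(C)C(C)(C)C)[C@H](O[Si](C)(C)C(C)(C)C)C(CC[C@@H](COCc4ccc(OC)cc4)C=C)=C(C)[C@@H]2[C@@H]1OC(=O)c1ccccc1 | intermediate
35 | 2α,22α-diol | C=C[C@H](OCc3ccc(OC)cc3)[C@@]1(O)CC[C@]2(C)[C@@H](O[Si](C)(C)C(C)(C)C)[C@H](O[Si](C)(C)C(C)(C)C)C(CC[C@@H](COCc4ccc(OC)cc4)C=C)=C(C)[C@@H]2[C@@H]1O | intermediate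
36 | 22α-mesylate, 2α-OH (key precursor) | C=C[C@H](OCc3ccc(OC)cc3)[C@@]1(O)CC[C@]2(C)[C@@H](O[Si](C)(C)C(C)(C)C)[C@H](O[Si](C)(C)C(C)(C)C)C(CC[C@@H](COCc4ccc(OC)cc4)C=C)=C(C)[C@@H]2[C@@H]1OS(C)(=O)=O | intermediate
37 | diethylaluminium 2-alkoxide of 36 | C=C[C@H](OCc3ccc(OC)cc3)[C@@]1(O[Al](CC)CC)CC[C@]2(C)[C@@H](O[Si](C)(C)C(C)(C)C)[C@H](O[Si](C)(C)C(C)(C)C)C(CC[C@@H](COCc4ccc(OC)cc4)C=C)=C(C)[C@@H]2[C@@H]1OS(C)(=O)=O | intermediate
38 | hydrindane ketone (key product), 22β-H, (3S)-OPMB | C=C[C@H](OCc3ccc(OC)cc3)C(=O)[C@@H]1CC[C@]2(C)[C@@H](O[Si](C)(C)C(C)(C)C)[C@H](O[Si](C)(C)C(C)(C)C)C(CC[C@@H](COCc4ccc(OC)cc4)C=C)=C(C)[C@@H]21 | intermediate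
39 | macrocyclic enone, C8=C9 (E/Z mixture) | O=C1[C@@H](OCc4ccc(OC)cc4)C=C[C@H](COCc5ccc(OC)cc5)CCC2=C(C)[C@@H]3[C@H]1CC[C@]3(C)[C@@H](O[Si](C)(C)C(C)(C)C)[C@@H]2O[Si](C)(C)C(C)(C)C | intermediate
40 | saturated macrocyclic ketone | O=C1[C@@H](OCc4ccc(OC)cc4)CC[C@H](COCc5ccc(OC)cc5)CCC2=C(C)[C@@H]3[C@H]1CC[C@]3(C)[C@@H](O[Si](C)(C)C(C)(C)C)[C@@H]2O[Si](C)(C)C(C)(C)C | intermediate
41 | C2 exocyclic methylene compound | C=C1[C@@H](OCc4ccc(OC)cc4)CC[C@H](COCc5ccc(OC)cc5)CCC2=C(C)[C@@H]3[C@H]1CC[C@]3(C)[C@@H](O[Si](C)(C)C(C)(C)C)[C@@H]2O[Si](C)(C)C(C)(C)C | intermediate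
42 | 3,11-diol, 27,29-bis-OTBS | C=C1[C@@H](O)CC[C@H](CO)CCC2=C(C)[C@@H]3[C@H]1CC[C@]3(C)[C@@H](O[Si](C)(C)C(C)(C)C)[C@@H]2O[Si](C)(C)C(C)(C)C | intermediate
43 | 3,11-diacetate, 27,29-bis-OTBS | C=C1[C@@H](OC(C)=O)CC[C@H](COC(C)=O)CCC2=C(C)[C@@H]3[C@H]1CC[C@]3(C)[C@@H](O[Si](C)(C)C(C)(C)C)[C@@H]2O[Si](C)(C)C(C)(C)C | intermediate
44 | CNP0193272.1 | C=C1[C@@H](OC(C)=O)CC[C@H](COC(C)=O)CCC2=C(C)[C@@H]3[C@H]1CC[C@]3(C)[C@@H](O)[C@@H]2O | target

## Step count and least certain steps

Total step count: 34. Longest linear sequence: 27 steps (steps 8 to 34, from 11).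

**Step 28 (key step).** The most likely failure is migration of the wrong group. If the decalin reacts through the chair with an axial mesylate, the C3 side chain is antiperiplanar to the leaving group and shifts instead of the ring bond. Simple ionisation with elimination, or Lewis-acid loss of the allylic C29 silyl ether, could also compete.

The fallback is a Wolff ring contraction, which causes the same C2–C23 shift but does not depend on the chair population. It sets out from 28 and returns at 38:
- Silylation of 28 with TBSOTf and 2,6-lutidine at −78 °C gives the bis-silyl ketone F1.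
- Thermodynamic formylation with NaH and HCO2Et at C22 gives the hydroxymethylene ketone F2.
- Deformylative diazo transfer with MsN3 and Et3N gives the 22-diazo ketone F3.
- Irradiation in MeOH gives the ring-contracted methyl ester F4; protonation of the ketene adduct on the convex face should place the ester α.
- iBu2AlH at −78 °C gives the aldehyde F5.
- Brown alkoxyallylboration with the (Z)-γ-(4-methoxybenzyloxy)allyl diisopinocampheylborane (from 4-methoxybenzyl allyl ether) fixes C3 by reagent control and gives the alcohol F6.
- Dess–Martin oxidation of F6 returns to 38.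

**Step 24 (inversion at C22).** The benzoate must approach from the concave α face. A slow displacement lets the activated alcohol revert, or lets the α-ketol epimerise or enolise, which would lose the configuration.

The fallback sets out from 29 and returns at 31. N-Bromosuccinimide in THF at −78 °C brominates the silyl enol ether on the convex face to give the 22β-bromo ketone F7, which has a smaller and better leaving group. CsO2CPh with 18-crown-6 in DMF then displaces bromide with inversion and gives 31.

**Step 25 (C2–C3 bond and C3 configuration).** The two chair transition states differ only in which α-carbon of the ketone lies next to chromium, so facial discrimination at the γ-carbon of the reagent may be poor and give the C3 epimer. Addition to the hindered ketone may also be slow.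

The fallback sets out from 31 and returns at 34, and it fixes C3 by reagent control:
- LiC(OMe)=C=CH2, premixed with CeCl3, adds to the ketone at −78 °C to give the allenyl carbinol F8.
- Aqueous oxalic acid unmasks the vinyl ketone F9.
- Corey–Bakshi–Shibata reduction with the (R)-oxazaborolidine and BH3·SMe2 gives the (3S)-diol F10.
- 4-Methoxybenzyl trichloroacetimidate with catalytic La(OTf)3 etherifies the secondary allylic hydroxyl and gives 34.

**Step 29 (ring-closing metathesis).** Closure of the eleven-membered ring is slow because of transannular strain, so intermolecular metathesis to dimers and oligomers, and isomerisation of the terminal alkenes, may take over.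

The fallback changes the scaffold on which the ring is closed. It sets out from 35 and returns at 40:
- Metathesis is run on the diol 35, where C2 is a quaternary carbinol carbon (gem-disubstituent effect) and the chain is held equatorial; this gives the bridged macrocycle F11.
- Hydrogenation over RhCl(PPh3)3 gives F12.
- Mesylation gives F13.
- The Et3Al-promoted ring contraction then delivers 40 directly.

Further compounds

F1 | step 28 | bis-TBS C2 ketone (27β,29α-bis-OTBS cis-decalone) | O=C1CC[C@]2(C)[C@@H](O[Si](C)(C)C(C)(C)C)[C@H](O[Si](C)(C)C(C)(C)C)C(CC[C@@H](COCc3ccc(OC)cc3)C=C)=C(C)[C@@H]2C1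
F2 | step 28 | 22-hydroxymethylene ketone | O=C1CC[C@]2(C)[C@@H](O[Si](C)(C)C(C)(C)C)[C@H](O[Si](C)(C)C(C)(C)C)C(CC[C@@H](COCc3ccc(OC)cc3)C=C)=C(C)[C@@H]2C1=CO
F3 | step 28 | 22-diazo ketone | O=C1CC[C@]2(C)[C@@H](O[Si](C)(C)C(C)(C)C)[C@H](O[Si](C)(C)C(C)(C)C)C(CC[C@@H](COCc3ccc(OC)cc3)C=C)=C(C)[C@@H]2C1=[N+]=[N-]
F4 | step 28 | ring-contracted methyl ester (22β-H) | COC(=O)[C@@H]1CC[C@]2(C)[C@@H](O[Si](C)(C)C(C)(C)C)[C@H](O[Si](C)(C)C(C)(C)C)C(CC[C@@H](COCc3ccc(OC)cc3)C=C)=C(C)[C@@H]21
F5 | step 28 | ring-contracted aldehyde (22β-H) | O=C[C@@H]1CC[C@]2(C)[C@@H](O[Si](C)(C)C(C)(C)C)[C@H](O[Si](C)(C)C(C)(C)C)C(CC[C@@H](COCc3ccc(OC)cc3)C=C)=C(C)[C@@H]21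
F6 | step 28 | syn alkoxyallylation product (C2 carbinol, (3S)-OPMB) | C=C[C@H](OCc3ccc(OC)cc3)[C@@H](O)[C@@H]1CC[C@]2(C)[C@@H](O[Si](C)(C)C(C)(C)C)[C@H](O[Si](C)(C)C(C)(C)C)C(CC[C@@H](COCc4ccc(OC)cc4)C=C)=C(C)[C@@H]21
F7 | step 24 | 22β-bromo ketone | O=C1CC[C@]2(C)[C@@H](O[Si](C)(C)C(C)(C)C)[C@H](O[Si](C)(C)C(C)(C)C)C(CC[C@@H](COCc3ccc(OC)cc3)C=C)=C(C)[C@@H]2[C@H]1Br
F8 | step 25 | 1-methoxyallenyl carbinol (2α-OH, 22α-OBz) | C=C=C(OC)[C@@]1(O)CC[C@]2(C)[C@@H](O[Si](C)(C)C(C)(C)C)[C@H](O[Si](C)(C)C(C)(C)C)C(CC[C@@H](COCc3ccc(OC)cc3)C=C)=C(C)[C@@H]2[C@@H]1OC(=O)c1ccccc1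
F9 | step 25 | hydroxy vinyl ketone (C3 ketone) | C=CC(=O)[C@@]1(O)CC[C@]2(C)[C@@H](O[Si](C)(C)C(C)(C)C)[C@H](O[Si](C)(C)C(C)(C)C)C(CC[C@@H](COCc3ccc(OC)cc3)C=C)=C(C)[C@@H]2[C@@H]1OC(=O)c1ccccc1
F10 | step 25 | (3S)-allylic alcohol, 2α-OH, 22α-OBz | C=C[C@H](O)[C@@]1(O)CC[C@]2(C)[C@@H](O[Si](C)(C)C(C)(C)C)[C@H](O[Si](C)(C)C(C)(C)C)C(CC[C@@H](COCc3ccc(OC)cc3)C=C)=C(C)[C@@H]2[C@@H]1OC(=O)c1ccccc1
F11 | step 29 | bridged macrocyclic decalin diol, C8=C9 (E/Z mixture) | C5[C@H](OCc3ccc(OC)cc3)[C@@]1(O)CC[C@]2(C)[C@@H](O[Si](C)(C)C(C)(C)C)[C@H](O[Si](C)(C)C(C)(C)C)C(CC[C@@H](COCc4ccc(OC)cc4)C=5)=C(C)[C@@H]2[C@@H]1O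
F12 | step 29 | saturated bridged macrocyclic decalin diol | C5[C@H](OCc3ccc(OC)cc3)[C@@]1(O)CC[C@]2(C)[C@@H](O[Si](C)(C)C(C)(C)C)[C@H](O[Si](C)(C)C(C)(C)C)C(CC[C@@H](COCc4ccc(OC)cc4)C5)=C(C)[C@@H]2[C@@H]1O
F13 | step 29 | 22α-mesylate of F12 | C5[C@H](OCc3ccc(OC)cc3)[C@@]1(O)CC[C@]2(C)[C@@H](O[Si](C)(C)C(C)(C)C)[C@H](O[Si](C)(C)C(C)(C)C)C(CC[C@@H](COCc4ccc(OC)cc4)C5)=C(C)[C@@H]2[C@@H]1OS(C)(=O)=O
A1 | alternative 1 | tricyclic C27 ketone with C29 methylene | C=C1[C@@H](OCc4ccc(OC)cc4)CC[C@H](COCc5ccc(OC)cc5)CCC2=C(C)[C@@H]3[C@H]1CC[C@]3(C)C(=O)C2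
A2 | alternative 2 | hydrindadienone with C23 ketone | O1CCOC1(C3=C4C(C)=C(CCCC(=O)OC)[C@@H](O[Si](C)(C)C(C)(C)C)[C@H](O[Si](C)(C)C(C)(C)C)[C@@]4(C)CC3=O)[C@@H](OCc2ccc(OC)cc2)CCO[Si](C)(C)C(C)(C)C
A3 | alternative 3 | tricyclic C3 ketone with the full carbon skeleton | C1C(=O)CC[C@H](COCc4ccc(OC)cc4)CCC2=C(C)[C@@H]3[C@H]1CC[C@]3(C)[C@@H](O[Si](C)(C)C(C)(C)C)[C@@H]2O[Si](C)(C)C(C)(C)C
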